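**Strategy**

The route rests on cutting the seven-membered 1,5-benzodioxepine ring (O7'–C5–C6–C7–O6' plus C6'/C7' of the lower chromone) that bridges C5 and C7 of the upper cyclohexene ring. Both rings close in one operation: a catechol acetal (1,3-benzodioxole with O6' and O7' both on C7) attached through C8 to a monocyclic γ-pyrone is ionised at O7'–C7, the (E)-vinylsilane on C4a attacks C7 through C6, and the released O7' captures the cation at C5, which O1 stabilises through C8a=C4a. This formal insertion of C5=C6 into the acetal sets C5, C6 and C7 from C8; silicon on C6 later becomes the hydroxyl.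

Key step: step 12

Remark: locants C2–C8a denote the upper (tetrahydro)chromone unit and primed locants the lower chromone, also in all precursors; the acetal carbon C7 of 18–20 is formed without control and both epimers should converge in step 12.

**Route**

Step 1
Reactants: 1 pentane-2,4-dione; 2 1-(chloromethyl)-4-methoxybenzene
Product: 3 6-(4-methoxyphenyl)hexane-2,4-dione
Conditions: LDA (2.2 equiv), THF, 0 °C; then 2, 0 °C to rt; aq. NH4Cl
Reagents that add atoms: none
Why: alkylation of the 1,3-diketone dianion should occur only at the terminal, more basic carbanion, giving the chain-extended diketone without alkylation at C3.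

Step 2
Reactants: 3 6-(4-methoxyphenyl)hexane-2,4-dione; 4 diethyl oxalate
Product: 6 ethyl 6-[2-(4-methoxyphenyl)ethyl]-4-oxo-4H-pyran-2-carboxylate, via triketo ester 5 (not isolated)
Conditions: NaOEt (2.2 equiv), EtOH, 0 °C to rt; then HCl (gas) in EtOH, reflux
Reagents that add atoms: none
Why: crossed Claisen condensation at the methyl terminus (preferred over the more hindered methylene) followed by acid-catalysed cyclodehydration of the 1,3,5-tricarbonyl array is the classical entry to 4-oxo-4H-pyran-2-carboxylates.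

Step 3
Reactants: 6 ethyl 6-[2-(4-methoxyphenyl)ethyl]-4-oxo-4H-pyran-2-carboxylate
Product: 7 ethyl 3-iodo-6-[2-(4-methoxyphenyl)ethyl]-4-oxo-4H-pyran-2-carboxylate
Conditions: TMPMgCl·LiCl (1.3 equiv), THF, −40 °C; then I2, −40 °C to rt
Reagents that add atoms: iodine (II)
Why: directed ortho-magnesiation with the hindered amide base should occur kinetically at C3, the only ring C–H flanked by both the ester and the pyranone carbonyl (chelation control), and iodinolysis then gives the 3-iodide.

Step 4
Reactants: 8 benzyl(chloro)dimethylsilane; 9 ethenylmagnesium bromide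
Product: 10 benzyl(ethenyl)dimethylsilane
Conditions: THF, 0 °C to rt
Reagents that add atoms: none
Why: nucleophilic substitution at silicon by the vinyl Grignard reagent gives the vinylsilane carrying the benzyldimethylsilyl group, which is robust to acid and base but later oxidisable after fluoride activation.

Step 5
Reactants: 7 ethyl 3-iodo-6-[2-(4-methoxyphenyl)ethyl]-4-oxo-4H-pyran-2-carboxylate; 10 benzyl(ethenyl)dimethylsilane
Product: 11 ethyl 3-[(E)-2-(benzyldimethylsilyl)ethenyl]-6-[2-(4-methoxyphenyl)ethyl]-4-oxo-4H-pyran-2-carboxylate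
Conditions: Pd(OAc)2 (5 mol %), P(o-tol)3 (10 mol %), Ag2CO3 (1.0 equiv), DMF, 70 °C
Reagents that add atoms: none
Why: the silver-assisted Heck reaction of a vinylsilane runs through the cationic pathway that suppresses desilylation and should give the (E)-2-silylalkenyl product by syn insertion and syn beta-hydride elimination.

Step 6
Reactants: 11 ethyl 3-[(E)-2-(benzyldimethylsilyl)ethenyl]-6-[2-(4-methoxyphenyl)ethyl]-4-oxo-4H-pyran-2-carboxylate
Product: 12 3-[(E)-2-(benzyldimethylsilyl)ethenyl]-2-(2,2-dibromoacetyl)-6-[2-(4-methoxyphenyl)ethyl]-4H-pyran-4-one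
Conditions: CH2Br2 (3.5 equiv), LDA (3.3 equiv), THF, −90 °C; then 11, −90 to −78 °C; AcOH quench at −78 °C
Reagents that add atoms: dibromomethane (BrCBr)
Why: acylation of dibromomethyllithium by the ester gives a dibromomethyl ketone that is enolised in situ and so protected from a second addition until the acidic quench, while the excess base should park the γ-pyrone as its lateral dienolate.

Step 7
Reactants: 13 1-(2-hydroxy-4,5-dimethoxyphenyl)ethan-1-one; 14 ethyl 3-phenylpropanoate
Product: 16 6,7-dimethoxy-2-(2-phenylethyl)-4H-chromen-4-one, via diketone 15 (not isolated)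
Conditions: NaH (4 equiv), THF, reflux; then conc. HCl, MeOH, reflux
Reagents that add atoms: none
Why: Claisen condensation of the acetophenone enolate with the ester gives the 1,3-diketone, which should undergo acid-catalysed cyclodehydration onto the ortho-phenol to the 2-substituted chromone.

Step 8
Reactants: 16 6,7-dimethoxy-2-(2-phenylethyl)-4H-chromen-4-one
Product: 17 6,7-dihydroxy-2-(2-phenylethyl)-4H-chromen-4-one
Conditions: BBr3 (4 equiv), CH2Cl2, −78 °C to rt; then MeOH, H2O
Reagents that add atoms: none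
Why: Lewis-acid cleavage of both aryl methyl ethers by BBr3 should liberate the catechol and leave the chromone untouched.

Step 9
Reactants: 12 3-[(E)-2-(benzyldimethylsilyl)ethenyl]-2-(2,2-dibromoacetyl)-6-[2-(4-methoxyphenyl)ethyl]-4H-pyran-4-one; 17 6,7-dihydroxy-2-(2-phenylethyl)-4H-chromen-4-one
Product: 18 2-({3-[(E)-2-(benzyldimethylsilyl)ethenyl]-6-[2-(4-methoxyphenyl)ethyl]-4-oxo-4H-pyran-2-yl}carbonyl)-6-(2-phenylethyl)-8H-[1,3]dioxolo[4,5-g]chromen-8-one (acetal carbon stereorandom)
Conditions: K2CO3 (3 equiv), degassed DMF, 0 °C to rt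
Reagents that add atoms: none
Why: double Williamson-type O-alkylation of the catechol by the alpha,alpha-dibromoketone (two SN2 displacements next to the carbonyl, the second intramolecular) should close the 2-acyl-1,3-benzodioxole, and because both oxygens end on the same carbon no regiochemical question arises.

Step 10
Reactants: 18 the 2-acyl-1,3-benzodioxole ketone
Product: 19 2-[(R)-{3-[(E)-2-(benzyldimethylsilyl)ethenyl]-6-[2-(4-methoxyphenyl)ethyl]-4-oxo-4H-pyran-2-yl}(hydroxy)methyl]-6-(2-phenylethyl)-8H-[1,3]dioxolo[4,5-g]chromen-8-one (C8 R; C7 as both epimers)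
Conditions: RuCl[(S,S)-TsDPEN](p-cymene) (2 mol %), HCO2H/Et3N (5:2), DMF, rt
Reagents that add atoms: none
Why: Noyori asymmetric transfer hydrogenation of the activated alpha,alpha-dioxy ketone should deliver hydride in the sense known for aryl alkyl ketones (pyranonyl as the pi-group, acetal carbon as the alkyl group), which sets C8 in the arrangement of the target (R here because the acetal carbon outranks C8a), while the vinylogous ester carbonyls and the vinylsilane are not reduced.

Step 11
Reactants: 19 the (R)-carbinol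
Product: 20 (R)-{3-[(E)-2-(benzyldimethylsilyl)ethenyl]-6-[2-(4-methoxyphenyl)ethyl]-4-oxo-4H-pyran-2-yl}[8-oxo-6-(2-phenylethyl)-8H-[1,3]dioxolo[4,5-g]chromen-2-yl]methyl acetate (C7 as both epimers)
Conditions: Ac2O, pyridine, DMAP (cat.), CH2Cl2, 0 °C to rt
Reagents that add atoms: acetic anhydride (CC(=O)OC(C)=O)
Why: DMAP-catalysed acylation of the secondary alcohol installs the acetate that protects O8 and serves as participating group in the next step, without touching C8.

Step 12
Reactants: 20 the (R)-acetate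
Product: 21 8-O-acetyl-6-(benzyldimethylsilyl)-6-deoxy-4'-methoxyaquisinenone G (5R,6S,7S,8S; target skeleton with SiMe2Bn in place of the 6-hydroxyl on the same face and the 8-hydroxyl acetylated)
Conditions: TMSOTf (0.5 equiv), 2,6-di-tert-butyl-4-methylpyridine (0.2 equiv), 4 Å MS, CH2Cl2, −78 to −20 °C; then sat. aq. NaHCO3
Reagents that add atoms: none
Why: Proposed new method: the silyl triflate should ionise the O7'–C7 bond of the benzodioxole with anchimeric help from the C8 acetate, C6 of the (E)-vinylsilane then attacks C7 of the resulting acetoxonium/oxocarbenium ion in a Prins-type step, and the released O7' (as its silyl ether) closes onto the C5 cation with loss of the silyl group, so that C5=C6 is formally inserted into the acetal C–O bond. The closest known reaction types are Lewis-acid Prins cyclisations of acetals onto alkenes that end by capture with an oxygen nucleophile, ring enlargement of cyclic acetals by enol ethers, and acid-mediated cyclisation of hydroxy vinylsilanes through beta-silyl cations that keep silicon. The carbocycle closes 6-endo-trig at the alkene (C6 onto the exocyclic cationic C7) and the dioxepine closes by intramolecular 1,3-diaxial attack of O7' on the cyclic C5 cation (seven-membered ring, exo with respect to the cation). C7 is set by anti opening of the acetoxonium ion, which places O6' trans to the C8 acetate; C6 is set by the (E)-alkene geometry in the chair-like closure, which leaves silicon trans to O6'; C5 is set by the tether, because after ring flip to the all-axial half-chair O7' can reach C5 only on the face of O6' and anti to the axial C6–Si bond. The step needs O7' (para to the chromone carbonyl, the better leaving group) and not O6' to leave, and needs ring closure at C5 to outrun loss of silicon; the electronic bias of the two catechol oxygens, the pre-organised diaxial array, the non-nucleophilic triflate counter-ion and low temperature should secure this.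

Step 13
Reactants: 21 8-O-acetyl-6-(benzyldimethylsilyl)-6-deoxy-4'-methoxyaquisinenone G
Product: 24 (+)-4'-methoxyaquisinenone G (5R,6S,7R,8S), via silanol 22 (not isolated), via 8-O-acetate 23 (not isolated)
Conditions: TBAF (2.2 equiv), THF, 0 °C; then KHCO3, 30% aq. H2O2, MeOH/THF, rt; then K2CO3, MeOH, 0 °C
Reagents that add atoms: hydrogen peroxide (OO)
Why: Tamao–Fleming oxidation, in which fluoride removes the benzyl group from silicon, basic peroxide converts the C6–Si bond into C6–OH with retention of configuration by 1,2-migration from silicon to oxygen, and carbonate methanolysis removes the acetate, so that no stereocentre is disturbed.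

**Compound list**

1 | pentane-2,4-dione | CC(=O)CC(C)=O | starting material
2 | 1-(chloromethyl)-4-methoxybenzene | COc1ccc(CCl)cc1 | starting material
3 | 6-(4-methoxyphenyl)hexane-2,4-dione | COc1ccc(CCC(=O)CC(C)=O)cc1 | intermediate
4 | diethyl oxalate | CCOC(=O)C(=O)OCC | starting material
5 | ethyl 8-(4-methoxyphenyl)-2,4,6-trioxooctanoate | CCOC(=O)C(=O)CC(=O)CC(=O)CCc1ccc(OC)cc1 | intermediate
6 | ethyl 6-[2-(4-methoxyphenyl)ethyl]-4-oxo-4H-pyran-2-carboxylate | CCOC(=O)c1cc(=O)cc(CCc2ccc(OC)cc2)o1 | intermediate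
7 | ethyl 3-iodo-6-[2-(4-methoxyphenyl)ethyl]-4-oxo-4H-pyran-2-carboxylate | CCOC(=O)c1oc(CCc2ccc(OC)cc2)cc(=O)c1I | intermediate
8 | benzyl(chloro)dimethylsilane | C[Si](C)(Cl)Cc1ccccc1 | starting material
9 | ethenylmagnesium bromide | C=C[Mg]Br | starting material
10 | benzyl(ethenyl)dimethylsilane | C=C[Si](C)(C)Cc1ccccc1 | intermediate
11 | ethyl 3-[(E)-2-(benzyldimethylsilyl)ethenyl]-6-[2-(4-methoxyphenyl)ethyl]-4-oxo-4H-pyran-2-carboxylate | CCOC(=O)c1oc(CCc2ccc(OC)cc2)cc(=O)c1/C=C/[Si](C)(C)Cc1ccccc1 | intermediate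
12 | 3-[(E)-2-(benzyldimethylsilyl)ethenyl]-2-(2,2-dibromoacetyl)-6-[2-(4-methoxyphenyl)ethyl]-4H-pyran-4-one | O=C(C(Br)Br)c1oc(CCc2ccc(OC)cc2)cc(=O)c1/C=C/[Si](C)(C)Cc1ccccc1 | intermediate
13 | 1-(2-hydroxy-4,5-dimethoxyphenyl)ethan-1-one | CC(=O)c1cc(OC)c(OC)cc1O | starting material
14 | ethyl 3-phenylpropanoate | CCOC(=O)CCc1ccccc1 | starting material
15 | 1-(2-hydroxy-4,5-dimethoxyphenyl)-5-phenylpentane-1,3-dione | COc1cc(O)c(C(=O)CC(=O)CCc2ccccc2)cc1OC | intermediate
16 | 6,7-dimethoxy-2-(2-phenylethyl)-4H-chromen-4-one | COc1cc2oc(CCc3ccccc3)cc(=O)c2cc1OC | intermediate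
17 | 6,7-dihydroxy-2-(2-phenylethyl)-4H-chromen-4-one | Oc1cc2oc(CCc3ccccc3)cc(=O)c2cc1O | intermediate
18 | 2-({3-[(E)-2-(benzyldimethylsilyl)ethenyl]-6-[2-(4-methoxyphenyl)ethyl]-4-oxo-4H-pyran-2-yl}carbonyl)-6-(2-phenylethyl)-8H-[1,3]dioxolo[4,5-g]chromen-8-one (acetal carbon stereorandom) | COc1ccc(CCc2cc(=O)c(/C=C/[Si](C)(C)Cc3ccccc3)c(o2)C(=O)C2Oc3cc4oc(CCc5ccccc5)cc(=O)c4cc3O2)cc1 | intermediate
19 | 2-[(R)-{3-[(E)-2-(benzyldimethylsilyl)ethenyl]-6-[2-(4-methoxyphenyl)ethyl]-4-oxo-4H-pyran-2-yl}(hydroxy)methyl]-6-(2-phenylethyl)-8H-[1,3]dioxolo[4,5-g]chromen-8-one (acetal carbon as both epimers) | COc1ccc(CCc2cc(=O)c(/C=C/[Si](C)(C)Cc3ccccc3)c(o2)[C@@H](O)C2Oc3cc4oc(CCc5ccccc5)cc(=O)c4cc3O2)cc1 | intermediate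
20 | (R)-{3-[(E)-2-(benzyldimethylsilyl)ethenyl]-6-[2-(4-methoxyphenyl)ethyl]-4-oxo-4H-pyran-2-yl}[8-oxo-6-(2-phenylethyl)-8H-[1,3]dioxolo[4,5-g]chromen-2-yl]methyl acetate (acetal carbon as both epimers) | COc1ccc(CCc2cc(=O)c(/C=C/[Si](C)(C)Cc3ccccc3)c(o2)[C@@H](OC(C)=O)C2Oc3cc4oc(CCc5ccccc5)cc(=O)c4cc3O2)cc1 | intermediate
21 | 8-O-acetyl-6-(benzyldimethylsilyl)-6-deoxy-4'-methoxyaquisinenone G (5R,6S,7S,8S) | COc1ccc(CCc2cc(=O)c3c(o2)[C@@H](OC(C)=O)[C@@H]2Oc4cc5c(=O)cc(CCc6ccccc6)oc5cc4O[C@H]3[C@@H]2[Si](C)(C)Cc2ccccc2)cc1 | intermediate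
22 | 8-O-acetyl-6-deoxy-6-[hydroxy(dimethyl)silyl]-4'-methoxyaquisinenone G | COc1ccc(CCc2cc(=O)c3c(o2)[C@@H](OC(C)=O)[C@@H]2Oc4cc5c(=O)cc(CCc6ccccc6)oc5cc4O[C@H]3[C@@H]2[Si](C)(C)O)cc1 | intermediate
23 | 8-O-acetyl-4'-methoxyaquisinenone G (5R,6S,7R,8S) | COc1ccc(CCc2cc(=O)c3c(o2)[C@@H](OC(C)=O)[C@@H]2Oc4cc5c(=O)cc(CCc6ccccc6)oc5cc4O[C@H]3[C@@H]2O)cc1 | intermediate
24 | (+)-4'-methoxyaquisinenone G (5R,6S,7R,8S) | COc1ccc(CCc2cc(=O)c3c(o2)[C@@H](O)[C@@H]2Oc4cc5c(=O)cc(CCc6ccccc6)oc5cc4O[C@H]3[C@@H]2O)cc1 | target

**Step count and risks**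

Total step count: 13. Longest linear sequence: 10 steps (steps 1, 2, 3, 5, 6, 9, 10, 11, 12, 13).

Steps most likely to fail:

1. Step 12 (Proposed new method). The beta-silyl cation at C5 may lose silicon before O7' closes the dioxepine, or the ring-closed product may re-ionise and then lose silicon. The wrong acetal C–O bond (O6'–C7) may ionise. Ionisation may also be slow because both pyranone carbonyls bind the silyl triflate. The fallback uses known chemistry, sets out from 20 and returns at 24. A vinylsilane-terminated Prins cyclisation with ipso loss of silicon (SnCl4, CH2Cl2, −78 °C) should give the 5,6-ene with free 7'-hydroxyl, (7R,8S)-8-acetoxy-7-aryloxy-7,8-dihydrochromenone F1. Epoxidation with dimethyldioxirane (acetone, 0 °C) anti to the allylic aryloxy group should give the 5,6-epoxide F2, cis to the 8-acetoxy group. K2CO3 in MeOH should then open the epoxide at C5 by trans-diaxial attack of the phenoxide O7' and methanolyse the acetate, passing through 23 to 24.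

2. Step 13. The C6–Si and C5–O7' bonds are trans-diaxial, so fluoride or peroxide activation of silicon may trigger anti-periplanar beta-elimination across C5–C6 instead of oxidation. The fallback sets out from 21 and returns at 24. The elimination is run on purpose (CsF, DMF, 60 °C; then K2CO3, MeOH) to give the deacetylated dienyl phenol F3. Hydroxyl-directed epoxidation (VO(acac)2 cat., t-BuOOH, CH2Cl2) syn to the homoallylic 8-hydroxyl should give the epoxy alcohol F4. K2CO3 in DMF should then close the dioxepine by phenoxide opening of the epoxide at C5, giving 24.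

3. Step 3. The amide base may deprotonate the acidic lateral CH2 next to C6 of the pyranone (dienolate formation) instead of the ring C3–H, or attack the ester. The fallback sets out from 1 and returns at 7; it removes the lateral protons for the metalation. Boron-templated aldol condensation of 1 with 4-methoxybenzaldehyde (B2O3, B(OBu)3, n-BuNH2, EtOAc, 70 °C; then aq. HCl) should give (E)-6-(4-methoxyphenyl)hex-5-ene-2,4-dione F5. Claisen condensation with 4 and cyclodehydration as in step 2 should give the styryl pyranone ester F6. Magnesiation and iodination as in step 3 should then give the 3-iodide F7. Diimide reduction of the styrenic double bond (2-nitrobenzenesulfonylhydrazide, Et3N, CH2Cl2, rt) should leave the iodide and the pyranone intact and give 7.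

Further compounds
F1 | step 12 | (7R,8S)-7-{[7-hydroxy-4-oxo-2-(2-phenylethyl)-4H-chromen-6-yl]oxy}-2-[2-(4-methoxyphenyl)ethyl]-4-oxo-7,8-dihydro-4H-chromen-8-yl acetate | COc1ccc(CCc2cc(=O)c3c(o2)[C@@H](OC(C)=O)[C@H](Oc4cc5c(=O)cc(CCc6ccccc6)oc5cc4O)C=C3)cc1
F2 | step 12 | 5,6-epoxide of F1 with the oxirane cis to the 8-acetoxy group and trans to the 7-aryloxy group | COc1ccc(CCc2cc(=O)c3c(o2)[C@@H](OC(C)=O)[C@H](Oc4cc5c(=O)cc(CCc6ccccc6)oc5cc4O)[C@H]4O[C@@H]34)cc1
F3 | step 13 | (7R,8S)-8-hydroxy-7-{[7-hydroxy-4-oxo-2-(2-phenylethyl)-4H-chromen-6-yl]oxy}-2-[2-(4-methoxyphenyl)ethyl]-7,8-dihydro-4H-chromen-4-one | COc1ccc(CCc2cc(=O)c3c(o2)[C@@H](O)[C@H](Oc4cc5c(=O)cc(CCc6ccccc6)oc5cc4O)C=C3)cc1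
F4 | step 13 | 5,6-epoxide of F3 with the oxirane cis to the 8-hydroxyl and trans to the 7-aryloxy group | COc1ccc(CCc2cc(=O)c3c(o2)[C@@H](O)[C@H](Oc4cc5c(=O)cc(CCc6ccccc6)oc5cc4O)[C@H]4O[C@@H]34)cc1
F5 | step 3 | (E)-6-(4-methoxyphenyl)hex-5-ene-2,4-dione | COc1ccc(/C=C/C(=O)CC(C)=O)cc1
F6 | step 3 | ethyl 6-[(E)-2-(4-methoxyphenyl)ethenyl]-4-oxo-4H-pyran-2-carboxylate | CCOC(=O)c1cc(=O)cc(/C=C/c2ccc(OC)cc2)o1
F7 | step 3 | ethyl 3-iodo-6-[(E)-2-(4-methoxyphenyl)ethenyl]-4-oxo-4H-pyran-2-carboxylate | CCOC(=O)c1oc(/C=C/c2ccc(OC)cc2)cc(=O)c1I
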